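**Retrosynthetic overview**

1. Feature: ring A, the cyclopentane C1–C11–C10–C9–C7, shares the C1–C7 bond with ring B (C1–C8–C5–C6–C7). Its three carbons C9(Me2)–C10–C11 lie across what is the C1=C7 double bond of a 2-carbomethoxycyclopentenone that already carries C2 (ester) and C8 (ketone) on C1.
2. Late disconnections: the C3–acyl bond (O-acylation, then O→C acyl shift), C2–C3 (Dieckmann closure of ring C, C1–C2–C3–C4–C5–C8), then C5–C4 and C5–CH3 (aldol/oxidation and enolate methylation).
3. The carbinol carbon C12 comes from the exocyclic methylene C10=C12 (hydroboration from the convex face, oxidation, two methyl additions) while C8 is masked as a dioxolane.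
4. Key disconnection: C7–C9 and C1–C11 by an enantioselective palladium–trimethylenemethane [3+2] cycloaddition of the gem-dimethyl donor 3 to the enone ester 7.
5. Ring order: ring B (bought) → ring A (step 5) → ring C (step 17).

Key step: step 5

Atom labels used throughout: C1 quaternary ring-fusion carbon; C2 carbonyl carbon on C1 (ester, later ring ketone); C3 acyl-bearing carbon; C4 enol carbon; C5 methyl-bearing bridgehead; C6 ring CH2; C7 ring-fusion CH; C8 bridging ketone; C9 CMe2; C10 CH carrying the side chain; C11 ring CH2; C12 carbinol carbon. "Convex face" means the face of the cis-fused rings A/B that carries C2 and the C7 hydrogen.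

Assumption: the antipode of the phosphoramidite ligand that gives the (3aS,6aS) adduct 8 is taken to be identified in a pilot run; both antipodes are accessible.

**Route**

Step 1
Reactants: 1 ethyl 2-[(trimethylsilyl)methyl]prop-2-enoate
Product: 2 2-methyl-3-[(trimethylsilyl)methyl]but-3-en-2-ol
Conditions: MeMgBr (3 equiv), Et2O, 0 °C → rt; aq. NH4Cl
Reagents that add atoms: methylmagnesium bromide, C[Mg]Br
Why: Double Grignard 1,2-addition to the ester of an α-substituted acrylate should give the tertiary allylic alcohol and leave the allylsilane untouched.

Step 2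
Reactants: 2 2-methyl-3-[(trimethylsilyl)methyl]but-3-en-2-ol
Product: 3 2-methyl-3-[(trimethylsilyl)methyl]but-3-en-2-yl acetate (gem-dimethyl trimethylenemethane donor)
Conditions: Ac2O, Et3N, DMAP (cat.), CH2Cl2, rt
Reagents that add atoms: acetic anhydride, CC(=O)OC(C)=O
Why: DMAP-catalysed acylation (nucleophilic catalysis) esterifies the tertiary alcohol under basic conditions that the acid-sensitive allylsilane tolerates.

Step 3
Reactants: 4 methyl 2-oxocyclopentane-1-carboxylate
Product: 5 methyl 2-oxo-1-(phenylselanyl)cyclopentane-1-carboxylate (racemic)
Conditions: PhSeCl, pyridine, CH2Cl2, 0 °C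
Reagents that add atoms: benzeneselenenyl chloride, Cl[Se]c1ccccc1
Why: α-Selenenylation of the β-keto ester through its enol places selenium on the doubly activated carbon C1.

Step 4
Reactants: 5 methyl 2-oxo-1-(phenylselanyl)cyclopentane-1-carboxylate
Product: 7 methyl 5-oxocyclopent-1-ene-1-carboxylate, via selenoxide 6 (not isolated)
Conditions: 30% H2O2, CH2Cl2, 0 °C → rt; short silica plug, used at once
Reagents that add atoms: none
Why: Oxidation to the selenoxide is followed by syn-elimination toward the only β-hydrogens (on C7), which gives the C1=C7 enone; it dimerises readily and is therefore not stored.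

Step 5
Reactants: 3 2-methyl-3-[(trimethylsilyl)methyl]but-3-en-2-yl acetate (1.5 equiv); 7 methyl 5-oxocyclopent-1-ene-1-carboxylate
Product: 8 methyl (3aS,6aS)-4,4-dimethyl-5-methylidene-1-oxooctahydropentalene-6a-carboxylate (cis-fused; C2 ester and C7–H on the same face)
Conditions: Pd(dba)2 (5 mol%), BINOL-derived phosphoramidite carrying a trans-2,5-di(2-naphthyl)pyrrolidine amine unit (10 mol%), toluene, 25 → 45 °C, slow addition of 7
Reagents that add atoms: none
Why: Proposed new method: zerovalent palladium ionises the tertiary allylic acetate of 3 and the released acetate removes the silyl group, giving a zwitterionic trimethylenemethane–palladium complex whose fast η3–η3 equilibration should put the metal on the unsubstituted allyl part and the negative charge on the CMe2 terminus C9, which adds to the β-carbon C7 of the doubly activated enone before the β-keto ester enolate attacks the π-allyl terminus C11 through C1. The closest known reaction is the palladium-catalysed trimethylenemethane [3+2] cycloaddition of the parent and of monosubstituted donors (which bond through their substituted terminus) to cyclic enones and alkylidene β-dicarbonyl acceptors under chiral phosphoramidite control; a gem-dimethyl donor has not been shown. Ring A (C1–C11–C10–C9–C7) closes by intramolecular allylic alkylation, a 5-exo-type attack of the enolate carbon on the allyl terminus that leaves C10=C12 exocyclic. C7 is set in the conjugate addition by the chiral ligand, which selects the enone face, and C1 follows because the three-carbon tether can reach only the enolate face on which it already sits, so the fusion must be cis. The step needs regiocontrol (C9 and not C11 bonding to C7) and face control: slow addition of 7 lets the first-formed complex equilibrate before it is trapped and the ketone C8 and ester C2 make C7 electrophilic enough to accept a tertiary carbon, while face control rests on the ligand.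

Step 6
Reactants: 8 methyl (3aS,6aS)-4,4-dimethyl-5-methylidene-1-oxooctahydropentalene-6a-carboxylate
Product: 9 C8 ethylene ketal of 8 (spiro-1,3-dioxolane at C8; methylene C10=C12 and ester C2 unchanged)
Conditions: Me3SiOCH2CH2OSiMe3, Me3SiOTf (5 mol%), CH2Cl2, −78 → 0 °C
Reagents that add atoms: 1,2-bis(trimethylsilyloxy)ethane, C[Si](C)(C)OCCO[Si](C)(C)C
Why: Silyl-triflate-catalysed ketalisation with the bis-silyl ether of ethylene glycol is aprotic, so the exocyclic alkene should not migrate, and it masks C8 against the borane and Grignard reagents that follow.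

Step 7
Reactants: 9 C8 ethylene ketal of 8
Product: 11 ketal ester alcohol with C12H2OH on the concave face of C10 (10S), via B-alkyl-9-BBN 10 (not isolated)
Conditions: 9-BBN (1.5 equiv), THF, 0 → 40 °C; then aq. NaOH, H2O2, 0 °C
Reagents that add atoms: hydrogen peroxide, OO
Why: Anti-Markovnikov hydroboration–oxidation puts boron on C12 and delivers hydrogen to C10 from the convex face of the cis-fused diquinane (the concave face is screened by ring B and its dioxolane), which sets C10 with the side chain on the concave face.

Step 8
Reactants: 11 ketal ester alcohol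
Product: 12 ketal ester aldehyde (C12 formyl on the concave face of C10)
Conditions: DMP (1,1,1-triacetoxy-1,1-dihydro-1,2-benziodoxol-3(1H)-one), pyridine, CH2Cl2, 0 °C; used directly
Reagents that add atoms: none
Why: Buffered hypervalent-iodine oxidation of the primary alcohol is non-enolising, so the α-stereocentre C10 of the aldehyde should be preserved.

Step 9
Reactants: 12 ketal ester aldehyde
Product: 13 secondary alcohol (C10–CH(OH)CH3, mixture of carbinol epimers)
Conditions: MeMgBr, THF, −78 °C
Reagents that add atoms: methylmagnesium bromide, C[Mg]Br
Why: Grignard addition to the aldehyde is far faster than attack on the hindered ester at quaternary C1 or on the ketal, and the carbinol configuration is of no consequence.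

Step 10
Reactants: 13 secondary alcohol
Product: 14 methyl ketone (C10–C(=O)CH3 on the concave face)
Conditions: DMP, CH2Cl2, rt
Reagents that add atoms: none
Why: Hypervalent-iodine oxidation of the secondary alcohol gives the methyl ketone under neutral conditions that do not epimerise C10.

Step 11
Reactants: 14 methyl ketone
Product: 15 tertiary alcohol (C10–C(CH3)2OH; C8 still ketalised)
Conditions: MeMgBr (excess), THF, −78 → 0 °C
Reagents that add atoms: methylmagnesium bromide, C[Mg]Br
Why: Grignard addition to the ketone completes the carbinol C12; any competing enolisation should take place on the methyl side and so cannot touch C10, and the C1 ester is too hindered to react.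

Step 12
Reactants: 15 tertiary alcohol ketal
Product: 16 hydroxy keto ester (C8 ketone free; C12 carbinol on the concave face)
Conditions: 1 M HCl, THF, rt
Reagents that add atoms: water, O
Why: Acid-catalysed ketal hydrolysis unmasks C8 under conditions mild enough for the tertiary alcohol, which is trans to ester C2 and therefore cannot lactonise.

Step 13
Reactants: 16 hydroxy keto ester
Product: 17 triethylsilyl ether of 16
Conditions: Et3SiOTf, 2,6-lutidine, CH2Cl2, −78 → 0 °C
Reagents that add atoms: triethylsilyl trifluoromethanesulfonate, CC[Si](CC)(CC)OS(=O)(=O)C(F)(F)F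
Why: Silyl triflate silylation caps the tertiary hydroxyl so that its alkoxide cannot add to C8 and fragment the ring during the enolate steps.

Step 14
Reactants: 17 triethylsilyl ether
Product: 18 C5-methyl ketone (mixture of C5 epimers)
Conditions: LiN(i-Pr)2 (1.05 equiv), THF, −78 °C; MeI, −78 → −20 °C
Reagents that add atoms: iodomethane, CI
Why: Kinetic enolate alkylation takes place at C5, the only enolisable α-position of ketone C8 (C1 is quaternary), and both epimers converge to one enolate in the next step.

Step 15
Reactants: 18 C5-methyl ketone
Product: 19 aldol (5S; C5 carries CH3 on the concave face and CH(OH)CH3 on the convex face, carbinol epimers)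
Conditions: LiN(i-Pr)2, THF, −78 → −20 °C; CH3CHO, −78 °C; AcOH, −78 °C
Reagents that add atoms: acetaldehyde, CC=O
Why: Aldol addition of the tetrasubstituted lithium enolate takes acetaldehyde from the convex face (the concave face is blocked by the C10 side chain), which sets quaternary C5 with C4 cis to ester C2, and the cold acidic quench forestalls retro-aldol and lactonisation onto C2.

Step 16
Reactants: 19 aldol
Product: 20 5-acetyl-5-methyl keto ester (1,3-diketone with acetyl cis to ester C2)
Conditions: DMP, CH2Cl2, rt
Reagents that add atoms: none
Why: Neutral hypervalent-iodine oxidation converts the β-hydroxy ketone into the non-enolisable 1,3-diketone without the base that would trigger retro-aldol or retro-Claisen cleavage.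

Step 17
Reactants: 20 5-acetyl-5-methyl keto ester
Product: 21 8-hydroxy-4,4,7-trimethyl-3-[2-(triethylsilyloxy)propan-2-yl]tricyclo[5.3.1.0(1,5)]undec-8-ene-10,11-dione (enol of the ring C 1,3-dione)
Conditions: LiN(SiMe3)2 (3 equiv), THF, −78 → 0 °C; cold dilute HCl
Reagents that add atoms: none
Why: Dieckmann condensation: the acetyl methyl is the only enolisable position, its enolate carbon C3 attacks the cis ester C2 to close the six-membered ring C, and formation of the dione enolate makes the closure irreversible while excess amide base keeps free methoxide from attacking C8.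

Step 18
Reactants: 21 tricyclic enol dione; 22 2-methylpropanoyl chloride
Product: 24 triethylsilyl ether of the target, via enol isobutyrate 23 (not isolated)
Conditions: Et3N, CH2Cl2, 0 °C; then DMAP (0.2 equiv), MeCN, rt
Reagents that add atoms: none
Why: O-acylation of the cyclic 1,3-dione followed by DMAP-catalysed O→C acyl migration (a Fries-type rearrangement of the enol ester) should give the 2-acyl-1,3-dione, which is held as its chelated enol; O-acylation at the C2 oxygen instead would converge on the same product.

Step 19
Reactants: 24 triethylsilyl ether of the target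
Product: 25 (1S,3S,5S,7S)-8-hydroxy-3-(2-hydroxypropan-2-yl)-4,4,7-trimethyl-9-(2-methylpropanoyl)tricyclo[5.3.1.0(1,5)]undec-8-ene-10,11-dione (CNP0267234.1)
Conditions: HF·pyridine, THF, 0 °C → rt
Reagents that add atoms: none
Why: Fluoride-driven cleavage of the tertiary silyl ether releases the carbinol under conditions the acidic triketone enol tolerates.

**Compound list**

1 | ethyl 2-[(trimethylsilyl)methyl]prop-2-enoate | CCOC(=O)C(=C)C[Si](C)(C)C | starting material
2 | 2-methyl-3-[(trimethylsilyl)methyl]but-3-en-2-ol | CC(C)(O)C(=C)C[Si](C)(C)C | intermediate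
3 | 2-methyl-3-[(trimethylsilyl)methyl]but-3-en-2-yl acetate | CC(C)(OC(C)=O)C(=C)C[Si](C)(C)C | intermediate
4 | methyl 2-oxocyclopentane-1-carboxylate | COC(=O)C1CCCC1=O | starting material
5 | methyl 2-oxo-1-(phenylselanyl)cyclopentane-1-carboxylate (racemic) | COC(=O)C1(CCCC1=O)[Se]c1ccccc1 | intermediate
6 | methyl 2-oxo-1-(benzeneseleninyl)cyclopentane-1-carboxylate (selenoxide, not isolated) | COC(=O)C1(CCCC1=O)[Se](=O)c1ccccc1 | intermediate
7 | methyl 5-oxocyclopent-1-ene-1-carboxylate | COC(=O)C1=CCCC1=O | intermediate
8 | methyl (3aS,6aS)-4,4-dimethyl-5-methylidene-1-oxooctahydropentalene-6a-carboxylate | COC(=O)[C@@]12CC(=C)C(C)(C)[C@@H]1CCC2=O | intermediate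
9 | C8 ethylene ketal of 8 | COC(=O)[C@@]12CC(=C)C(C)(C)[C@@H]1CCC21OCCO1 | intermediate
10 | B-alkyl-9-BBN adduct of 9 (boron on C12, C10–H convex; not isolated) | COC(=O)[C@@]12C[C@H](CB3C4CCCC3CCC4)C(C)(C)[C@@H]1CCC21OCCO1 | intermediate
11 | ketal ester primary alcohol (10S, CH2OH concave) | COC(=O)[C@@]12C[C@H](CO)C(C)(C)[C@@H]1CCC21OCCO1 | intermediate
12 | ketal ester aldehyde | COC(=O)[C@@]12C[C@H](C=O)C(C)(C)[C@@H]1CCC21OCCO1 | intermediate
13 | ketal ester secondary alcohol (carbinol epimers) | COC(=O)[C@@]12C[C@H](C(C)O)C(C)(C)[C@@H]1CCC21OCCO1 | intermediate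
14 | ketal ester methyl ketone | COC(=O)[C@@]12C[C@H](C(C)=O)C(C)(C)[C@@H]1CCC21OCCO1 | intermediate
15 | ketal ester tertiary alcohol | COC(=O)[C@@]12C[C@H](C(C)(C)O)C(C)(C)[C@@H]1CCC21OCCO1 | intermediate
16 | hydroxy keto ester | COC(=O)[C@@]12C[C@H](C(C)(C)O)C(C)(C)[C@@H]1CCC2=O | intermediate
17 | triethylsilyl ether of 16 | COC(=O)[C@@]12C[C@H](C(C)(C)O[Si](CC)(CC)CC)C(C)(C)[C@@H]1CCC2=O | intermediate
18 | C5-methyl ketone (C5 epimers) | COC(=O)[C@@]12C[C@H](C(C)(C)O[Si](CC)(CC)CC)C(C)(C)[C@@H]1CC(C)C2=O | intermediate
19 | aldol (5S; carbinol epimers) | COC(=O)[C@@]12C[C@H](C(C)(C)O[Si](CC)(CC)CC)C(C)(C)[C@@H]1C[C@@](C)(C(C)O)C2=O | intermediate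
20 | 5-acetyl-5-methyl keto ester | COC(=O)[C@@]12C[C@H](C(C)(C)O[Si](CC)(CC)CC)C(C)(C)[C@@H]1C[C@@](C)(C(C)=O)C2=O | intermediate
21 | 8-hydroxy-4,4,7-trimethyl-3-[2-(triethylsilyloxy)propan-2-yl]tricyclo[5.3.1.0(1,5)]undec-8-ene-10,11-dione | C1=C(O)[C@]2(C)C[C@H]3C(C)(C)[C@@H](C(C)(C)O[Si](CC)(CC)CC)C[C@@]3(C1=O)C2=O | intermediate
22 | 2-methylpropanoyl chloride | CC(C)C(Cl)=O | starting material
23 | enol isobutyrate of 21 (drawn as the C4–O ester; not isolated) | C1=C(OC(=O)C(C)C)[C@]2(C)C[C@H]3C(C)(C)[C@@H](C(C)(C)O[Si](CC)(CC)CC)C[C@@]3(C1=O)C2=O | intermediate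
24 | triethylsilyl ether of the target | CC(C)C(=O)C1=C(O)[C@]2(C)C[C@H]3C(C)(C)[C@@H](C(C)(C)O[Si](CC)(CC)CC)C[C@@]3(C1=O)C2=O | intermediate
25 | (1S,3S,5S,7S)-8-hydroxy-3-(2-hydroxypropan-2-yl)-4,4,7-trimethyl-9-(2-methylpropanoyl)tricyclo[5.3.1.0(1,5)]undec-8-ene-10,11-dione | CC(C)C(=O)C1=C(O)[C@]2(C)C[C@H]3C(C)(C)[C@@H](C(C)(C)O)C[C@@]3(C1=O)C2=O | target

**Step count and risks**

Total steps: 19. Longest linear sequence: 17 steps (from 4 through steps 3–19; the donor branch from 1 is equally long through steps 1, 2 and 5–19).

Steps most likely to fail:

Step 5. The complex may bond through its unsubstituted terminus (gem-dimethyl group ending next to C1), lose a proton from the tertiary π-allyl intermediate to give a diene, or simply be protodesilylated; the enantioselectivity may also be eroded by the hindered terminus. The fallback is a stepwise annulation with known reactions that sets out from 2 and 7 and comes back at 8. Alcohol 2 with PBr3 and a little pyridine in Et2O at −20 °C should give, with allylic transposition, [2-(bromomethyl)-3-methylbut-2-en-1-yl]trimethylsilane F1. Hosomi–Sakurai conjugate allylation of 7 with F1 under Cu(OTf)2 and a tert-butyl-bis(oxazoline) ligand is an established enantioselective reaction of cyclic alkylidene β-keto esters; the allylsilane reacts at its γ-carbon, the CMe2 terminus. It should give methyl (2R)-2-[3-(bromomethyl)-2-methylbut-3-en-2-yl]-5-oxocyclopentane-1-carboxylate F2 with C7 set by the ligand. K2CO3 in acetone then closes ring A by intramolecular C-alkylation of the β-keto ester (5-exo-tet) to give 8.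

Step 7. Hydrogen may be delivered to C10 with poor facial selectivity, because the exocyclic alkene lies far from the ring fusion that differentiates the two faces. The fallback sets out from 9 and comes back at 12. Anhydrous TsOH in benzene should move the double bond into the ring (C10=C11, the only endocyclic position because C9 is quaternary) to give the 10-methylcyclopentene ketal ester F3. SeO2 in dioxane oxidises the only allylic C–H bonds, those of the C12 methyl, to give the enal F4. Hydrogenation over Pd/C then adds hydrogen to C10=C11 from the convex face, now directly beside the ring fusion, and gives aldehyde 12.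

Step 15. Deprotonation of the concave-face C5–H in the major epimer of 18 may be incomplete, acetaldehyde may transfer a proton to the hindered enolate, or the aldolate may revert on warming. The fallback sets out from 17 and comes back at 19. α-Methylenation of 17 with paraformaldehyde and N-methylanilinium trifluoroacetate in THF at reflux should give the exocyclic enone F5. Conjugate reduction with LiBH(s-Bu)3 at −78 °C generates the same C5-methyl enolate regiospecifically without any deprotonation, and acetaldehyde traps it from the convex face (reductive aldol) to give 19.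

**Further compounds**

F1 | step 5 | [2-(bromomethyl)-3-methylbut-2-en-1-yl]trimethylsilane | CC(C)=C(CBr)C[Si](C)(C)C
F2 | step 5 | methyl (2R)-2-[3-(bromomethyl)-2-methylbut-3-en-2-yl]-5-oxocyclopentane-1-carboxylate (C1 epimers) | COC(=O)C1[C@H](C(C)(C)C(=C)CBr)CCC1=O
F3 | step 7 | C8 ethylene ketal of methyl (3aS,6aS)-4,4,5-trimethyl-1-oxo-1,2,3,3a,4,6a-hexahydropentalene-6a-carboxylate (C10=C11 alkene) | COC(=O)[C@@]12C=C(C)C(C)(C)[C@@H]1CCC21OCCO1
F4 | step 7 | corresponding enal (C12 formyl on C10=C11) | COC(=O)[C@@]12C=C(C=O)C(C)(C)[C@@H]1CCC21OCCO1
F5 | step 15 | C5-methylidene derivative of 17 (exocyclic enone) | COC(=O)[C@@]12C[C@H](C(C)(C)O[Si](CC)(CC)CC)C(C)(C)[C@@H]1CC(=C)C2=O
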